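One ratio runs my ledger for this flask: the lead of right-handed substrate over left-handed substrate, divided by the part of the charge that has reacted.

| setting | violet | blue | flask |
|---|---|---|---|
| left-handed substrate | 0.25 M | 1 M | 0.50 M |
| right-handed substrate | 0.25 M | 1 M | 0.50 M |
| gas | 180 mM (held) | 180 mM (held) | 180 mM (held) |
| free catalyst | 1 mol% | 1 mol% | 1 mol% |
| remark | run made earlier | run made earlier |  |
| time |  |  | 2.5 d |

| run | time / h | left-handed substrate / % | right-handed substrate / % |
|---|---|---|---|
| violet | 4.00 | 48.9 | 49.5 |
| violet | 8.00 | 48.6 | 49.4 |
| violet | 15.0 | 47.7 | 47.0 |
| violet | 25.0 | 45.8 | 46.2 |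
| violet | 50.0 | 44.0 | 44.0 |
| blue | 10.0 | 45.4 | 45.8 |
| blue | 20.0 | 42.5 | 44.1 |
| blue | 30.0 | 39.1 | 39.6 |
| blue | 40.0 | 38.0 | 37.7 |
| blue | 50.0 | 35.2 | 35.8 |

(scatter of a reading: 0.5 percentage points)

* part of the left-handed substrate and right-handed substrate charged together that has reacted at 2.5 d
* excess of left-handed product over right-handed product in the product at 2.5 d
* excess of right-handed substrate over left-handed substrate among what is left of the two at 2.5 d

- free catalyst is single-handed; left-handed substrate and right-handed substrate are mirror images of each other, charged as a racemate, each of them at the stated concentration
- at the start none of the gas is in solution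
- an excess is below zero if the other one leads

Every mole of the charge stands as substrate or as product, left-handed or right-handed. The racemate starts level. If no substrate changes hand, each surplus mole of left-handed product leaves one surplus mole of right-handed substrate behind, as in a plain kinetic resolution. The lead among the substrates, divided by what has reacted, is then the excess in the product.

I read the blue run at 50.0 h. Right-handed substrate stands at 35.8 %, left-handed substrate at 35.2 %, and 29.0 % has reacted. So the ratio is 2.07 %, and this is the ledger excess: the product excess that closed books require. Two readings with a scatter of 0.5 percentage points each make it uncertain by 2.44 %. One entry stays unseen, though: a right-handed mole that turns left-handed moves no total, yet it narrows the lead. So I commit to this figure for the product only if the books are closed, and these readings cannot show that they are.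

The forecast calls the flask “close to a plain racemic-rate problem”. It gives 21.5 % reacted (18.5 % to 25 %), a product excess of 2.1 % (0 % to 4.5 %) and a substrate excess of 0.6 % (0 % to 1.3 %). Its numbers give a ledger excess of 2.19 %, so its books close.

The flask gives 22.7 % reacted, a product excess of 32.9 % and a substrate excess of 0.193 %.

    partner + free catalyst + left-handed substrate → free catalyst + left-handed product (k = 22.0 M⁻² h⁻¹)
    free catalyst → spent catalyst (k = 0.0350 h⁻¹)
    partner ⇌ dormant form (K = 3.00, k = 0.0110 h⁻¹)
    partner + free catalyst + right-handed substrate → free catalyst + right-handed product (k = 11.0 M⁻² h⁻¹)
    gas ⇌ partner, rate k5*(csat - [partner]) (kL = 0.200 h⁻¹)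
    left-handed substrate ⇌ right-handed substrate (k = 0.160 h⁻¹)

At 0.621 d in this flask, left-handed substrate goes to product at 0.055 of the forward rate at which it turns into right-handed substrate, so the product step runs slower than that turning. The ledger excess of this flask is 0.658 %, and its product excess stands far above that. In the neighbour charged with 4 mol% of free catalyst, 54.9 % has reacted, the ledger excess is 0.594 %, and the product excess is 32.0 %.

The readings are calculated from invented constants.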